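**Strategy.** Everything rests on the C2–C3 bond of the dihydrofuran ring. C3 is an unsubstituted benzylic methylene, and C2 is a methine bonded to ring oxygen O1 and to the 1,1-disubstituted alkene. C2–C3 can therefore be made by letting a benzylic carbene at the future C3 insert into the allylic, oxygen-activated C–H bond of an aryl 2-alkylallyl ether. That single operation closes the five-membered ring, forms C2–C3 and fixes C2 as R. The precursor is the tosylhydrazone of a 2-allyloxybenzaldehyde whose two other phenols are MOM ethers, chosen so that the final unmasking needs only dilute acid and so that C5 can later be lithiated.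

Key step: step 5

Assumption: which antipode of the porphyrin ligand leads to (2R) cannot be derived with confidence for this substrate; it is fixed by one trial run with each antipode, both being accessible from (S)- or (R)-2,2-dimethylcyclopropanecarboxamide.

**Route**

Step 1
Reactants: 1 2-methylprop-2-en-1-ol (methallyl alcohol); 2 1-bromo-3-methylbut-2-ene (prenyl bromide)
Product: 4 6-methyl-2-methylidenehept-5-en-1-ol, via dilithiated methallyl alcohol 3 (not isolated)
Conditions: n-BuLi (2.2 equiv), TMEDA, Et2O, 0 °C to rt; 2, −78 °C to rt; H2O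
Reagents that add atoms: none
Why: Alkylation of an allylic dianion: twofold deprotonation of 1 gives an alkoxide-tethered 2-methylallyl anion whose two carbon termini are equivalent, so SN2 displacement of the primary allylic bromide can lead only to 4.

Step 2
Reactants: 5 2,4,6-trihydroxybenzaldehyde
Product: 6 2-hydroxy-4,6-bis(methoxymethoxy)benzaldehyde
Conditions: MOMCl (2.1 equiv), i-Pr2NEt (2.5 equiv), CH2Cl2, 0 °C to rt
Reagents that add atoms: chloromethyl methyl ether (MOMCl), COCCl
Why: Williamson-type O-alkylation with an α-chloro ether: the hydroxyl para to the formyl group and one ortho hydroxyl react, while the second ortho hydroxyl stays free because it is held in a hydrogen bond to the formyl oxygen and is alkylated much more slowly.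

Step 3
Reactants: 6 2-hydroxy-4,6-bis(methoxymethoxy)benzaldehyde; 4 6-methyl-2-methylidenehept-5-en-1-ol
Product: 7 2,4-bis(methoxymethoxy)-6-[(6-methyl-2-methylidenehept-5-en-1-yl)oxy]benzaldehyde
Conditions: PPh3, DIAD, THF, 0 °C to rt
Reagents that add atoms: none
Why: Mitsunobu etherification: the acidic chelated phenol is alkylated at the primary allylic carbon of 4 under neutral conditions that leave the acetals, the aldehyde and both alkenes alone, and direct and allylic-shift substitution of this 2-substituted allyl unit give the same ether.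

Step 4
Reactants: 7 2,4-bis(methoxymethoxy)-6-[(6-methyl-2-methylidenehept-5-en-1-yl)oxy]benzaldehyde; 8 4-methylbenzenesulfonohydrazide
Product: 9 N'-[(E)-{2,4-bis(methoxymethoxy)-6-[(6-methyl-2-methylidenehept-5-en-1-yl)oxy]phenyl}methylidene]-4-methylbenzenesulfonohydrazide
Conditions: MeOH, rt
Reagents that add atoms: none
Why: Hydrazone condensation: the aldehyde and the sulfonyl hydrazide should combine without added acid to the E-configured N-tosylhydrazone, so the MOM acetals are not at risk.

Step 5
Reactants: 9 N'-[(E)-{2,4-bis(methoxymethoxy)-6-[(6-methyl-2-methylidenehept-5-en-1-yl)oxy]phenyl}methylidene]-4-methylbenzenesulfonohydrazide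
Product: 11 (2R)-4,6-bis(methoxymethoxy)-2-(6-methylhepta-1,5-dien-2-yl)-2,3-dihydro-1-benzofuran, via aryldiazomethane 10 (not isolated)
Conditions: Co(P*) (3 mol%; divalent cobalt; P* = 5,15-bis(3,5-di-tert-butylphenyl)-10,20-bis{2,6-bis[2,2-dimethylcyclopropane-1-carboxamido]phenyl}porphyrinate, one antipode), Cs2CO3 (2 equiv), 1,4-dioxane, 40–60 °C, N2
Reagents that add atoms: none
Why: Cs2CO3 converts 9 into aryldiazomethane 10 (Bamford–Stevens), the cobalt porphyrin, a d7 metalloradical, takes up 10 with loss of N2 to give a cobalt-bound benzylic radical (trivalent cobalt), which abstracts one of the two allylic hydrogens on the oxygen-bound CH2 (1,5-hydrogen transfer, six-membered transition state), and the α-oxyallyl radical so formed attacks the cobalt-bound carbon, forming C2–C3 and returning divalent cobalt. The closest known reaction type is the enantioselective radical 1,5-C–H alkylation by aryl carbenes made in situ from aldehyde tosylhydrazones under chiral amidoporphyrin catalysis with divalent cobalt, here applied to an allylic ether carrying a 1,1-disubstituted alkene. The dihydrofuran ring closes by homolytic substitution at the benzylic carbon in a 5-exo-tet mode. C2 is controlled by the catalyst: the amide-lined chiral pocket of the D2-symmetric porphyrin decides which enantiotopic O–CH2 hydrogen is abstracted and which face of the planar allyl radical bonds to C3, and the ligand antipode is chosen so that (2R) results. The step needs hydrogen abstraction to outrun cyclopropanation or uncatalysed dipolar cycloaddition at the tethered alkene, abstraction from the OCH2O group of the second ortho substituent and carbene dimerisation, and it needs closure at the oxygen-bearing allyl terminus instead of the distal CH2. The substrate secures this because the allylic, oxygen-substituted C–H bond is by far the weakest one in a 1,5-relationship to the radical, because five-membered closure is kinetically preferred to the seven-membered alternative, and because the two ortho substituents, the aprotic solvent and the slow release of 10 from the sparingly soluble base keep the free diazo compound dilute, hindered and unprotonated.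

Step 6
Reactants: 11 (2R)-4,6-bis(methoxymethoxy)-2-(6-methylhepta-1,5-dien-2-yl)-2,3-dihydro-1-benzofuran
Product: 12 1-[(2R)-4,6-bis(methoxymethoxy)-2-(6-methylhepta-1,5-dien-2-yl)-2,3-dihydro-1-benzofuran-7-yl]-N,N-dimethylmethanamine
Conditions: Me2N=CH2 I (1.2 equiv), MeCN, rt to 40 °C; aq NaOH
Reagents that add atoms: N,N-dimethylmethylideneammonium iodide, C[N+](C)=C.[I-]
Why: Mannich-type electrophilic aromatic substitution by a preformed iminium ion: the 1,3,5-trioxygenated ring is far more nucleophilic than either alkene, and attack is expected at C7, next to the tied-back ring oxygen O1, in preference to C5, which is shielded by two flanking OMOM groups (the same preference that 5,7-dialkoxychromans show for C8 over C6).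

Step 7
Reactants: 12 1-[(2R)-4,6-bis(methoxymethoxy)-2-(6-methylhepta-1,5-dien-2-yl)-2,3-dihydro-1-benzofuran-7-yl]-N,N-dimethylmethanamine
Product: 14 1-[(2R)-7-[(dimethylamino)methyl]-4,6-bis(methoxymethoxy)-2-(6-methylhepta-1,5-dien-2-yl)-2,3-dihydro-1-benzofuran-5-yl]ethan-1-one, via C5 aryllithium 13 (not isolated)
Conditions: n-BuLi (1.2 equiv), THF, −20 to 0 °C; MeC(O)N(OMe)Me, −78 °C to rt; H2O
Reagents that add atoms: N-methoxy-N-methylacetamide, CC(=O)N(C)OC
Why: Directed ortho-metalation followed by acylation: C5–H is the only ring hydrogen left and lies between two OMOM groups that acidify it and chelate lithium, so it should be removed well before C2–H or C3–H2 at low temperature, and the aryllithium adds only once to the N-methoxy-N-methyl amide because the chelated tetrahedral adduct survives until the quench.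

Step 8
Reactants: 14 1-[(2R)-7-[(dimethylamino)methyl]-4,6-bis(methoxymethoxy)-2-(6-methylhepta-1,5-dien-2-yl)-2,3-dihydro-1-benzofuran-5-yl]ethan-1-one
Product: 15 1-[(2R)-7-[(dimethylamino)methyl]-4,6-dihydroxy-2-(6-methylhepta-1,5-dien-2-yl)-2,3-dihydro-1-benzofuran-5-yl]ethan-1-one
Conditions: HCl (2 M in MeOH), rt; aq NaHCO3 to pH 7
Reagents that add atoms: none
Why: Acid-catalysed acetal exchange with methanol: both MOM ethers sit ortho to the acetyl group and are therefore labile, whereas the protonated amine, the isolated alkenes and the allylic C2–O1 bond should tolerate dilute acid at room temperature.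

Step 9
Reactants: 16 methyl 3-oxopentanoate; 17 N-methoxy-N-methylpropanamide
Product: 19 methyl 4-methyl-3,5-dioxoheptanoate, via keto ester dianion 18 (not isolated)
Conditions: NaH, THF, 0 °C; n-BuLi, 0 °C; 17, −78 to 0 °C; aq HCl
Reagents that add atoms: none
Why: Acylation of a β-keto ester dianion at its γ-carbon: the more reactive C4 carbanion of 18 attacks the N-methoxy-N-methyl amide, whose chelated adduct prevents a second addition and keeps the acidic product from quenching unreacted dianion.

Step 10
Reactants: 19 methyl 4-methyl-3,5-dioxoheptanoate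
Product: 20 6-ethyl-4-hydroxy-5-methyl-2H-pyran-2-one
Conditions: DBU, toluene, 80 °C; aq HCl
Reagents that add atoms: none
Why: Base-mediated lactonisation: the enolate oxygen of the 5-keto group attacks the methyl ester in a 6-exo-trig closure, and loss of methanol followed by tautomerisation gives the 4-hydroxy-2-pyranone.

Step 11
Reactants: 15 1-[(2R)-7-[(dimethylamino)methyl]-4,6-dihydroxy-2-(6-methylhepta-1,5-dien-2-yl)-2,3-dihydro-1-benzofuran-5-yl]ethan-1-one; 20 6-ethyl-4-hydroxy-5-methyl-2H-pyran-2-one
Product: 22 3-{[(2R)-5-acetyl-4,6-dihydroxy-2-(6-methylhepta-1,5-dien-2-yl)-2,3-dihydro-1-benzofuran-7-yl]methyl}-6-ethyl-4-hydroxy-5-methyl-2H-pyran-2-one, via ortho-quinone methide 21 (not isolated)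
Conditions: 20 (1.5 equiv), 1,4-dioxane, 90 °C, N2
Reagents that add atoms: none
Why: Mannich-base exchange through an ortho-quinone methide: on heating, the phenolic benzylamine loses dimethylamine with help from the ortho hydroxyl at C6, and the nucleophilic C3 of the 4-hydroxypyranone adds to the exocyclic methylene in a Michael addition that restores the aromatic ring, while 15 has no free ring position and so cannot self-condense.

**Compound list**

1 | 2-methylprop-2-en-1-ol | C=C(C)CO | starting material
2 | 1-bromo-3-methylbut-2-ene | CC(C)=CCBr | starting material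
3 | lithium 2-(lithiomethyl)prop-2-en-1-olate (dilithiated methallyl alcohol) | [Li]CC(=C)CO[Li] | intermediate
4 | 6-methyl-2-methylidenehept-5-en-1-ol | C=C(CCC=C(C)C)CO | intermediate
5 | 2,4,6-trihydroxybenzaldehyde | O=Cc1c(O)cc(O)cc1O | starting material
6 | 2-hydroxy-4,6-bis(methoxymethoxy)benzaldehyde | COCOc1cc(O)c(C=O)c(OCOC)c1 | intermediate
7 | 2,4-bis(methoxymethoxy)-6-[(6-methyl-2-methylidenehept-5-en-1-yl)oxy]benzaldehyde | C=C(CCC=C(C)C)COc1cc(OCOC)cc(OCOC)c1C=O | intermediate
8 | 4-methylbenzenesulfonohydrazide | Cc1ccc(S(=O)(=O)NN)cc1 | starting material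
9 | N'-[(E)-{2,4-bis(methoxymethoxy)-6-[(6-methyl-2-methylidenehept-5-en-1-yl)oxy]phenyl}methylidene]-4-methylbenzenesulfonohydrazide | C=C(CCC=C(C)C)COc1cc(OCOC)cc(OCOC)c1/C=N/NS(=O)(=O)c1ccc(C)cc1 | intermediate
10 | 2-(diazomethyl)-1,5-bis(methoxymethoxy)-3-[(6-methyl-2-methylidenehept-5-en-1-yl)oxy]benzene | C=C(CCC=C(C)C)COc1cc(OCOC)cc(OCOC)c1C=[N+]=[N-] | intermediate
11 | (2R)-4,6-bis(methoxymethoxy)-2-(6-methylhepta-1,5-dien-2-yl)-2,3-dihydro-1-benzofuran | C=C(CCC=C(C)C)[C@H]1Cc2c(OCOC)cc(OCOC)cc2O1 | intermediate
12 | 1-[(2R)-4,6-bis(methoxymethoxy)-2-(6-methylhepta-1,5-dien-2-yl)-2,3-dihydro-1-benzofuran-7-yl]-N,N-dimethylmethanamine | C=C(CCC=C(C)C)[C@H]1Cc2c(OCOC)cc(OCOC)c(CN(C)C)c2O1 | intermediate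
13 | [(2R)-7-[(dimethylamino)methyl]-4,6-bis(methoxymethoxy)-2-(6-methylhepta-1,5-dien-2-yl)-2,3-dihydro-1-benzofuran-5-yl]lithium | C=C(CCC=C(C)C)[C@H]1Cc2c(OCOC)c([Li])c(OCOC)c(CN(C)C)c2O1 | intermediate
14 | 1-[(2R)-7-[(dimethylamino)methyl]-4,6-bis(methoxymethoxy)-2-(6-methylhepta-1,5-dien-2-yl)-2,3-dihydro-1-benzofuran-5-yl]ethan-1-one | C=C(CCC=C(C)C)[C@H]1Cc2c(OCOC)c(C(C)=O)c(OCOC)c(CN(C)C)c2O1 | intermediate
15 | 1-[(2R)-7-[(dimethylamino)methyl]-4,6-dihydroxy-2-(6-methylhepta-1,5-dien-2-yl)-2,3-dihydro-1-benzofuran-5-yl]ethan-1-one | C=C(CCC=C(C)C)[C@H]1Cc2c(O)c(C(C)=O)c(O)c(CN(C)C)c2O1 | intermediate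
16 | methyl 3-oxopentanoate | CCC(=O)CC(=O)OC | starting material
17 | N-methoxy-N-methylpropanamide | CCC(=O)N(C)OC | starting material
18 | sodium lithium 2,4-dienolate (dianion) of methyl 3-oxopentanoate | CC=C(O[Li])C=C(OC)O[Na] | intermediate
19 | methyl 4-methyl-3,5-dioxoheptanoate (racemic, enolisable at C4) | CCC(=O)C(C)C(=O)CC(=O)OC | intermediate
20 | 6-ethyl-4-hydroxy-5-methyl-2H-pyran-2-one | CCc1oc(=O)cc(O)c1C | intermediate
21 | (2R)-5-acetyl-4-hydroxy-7-methylidene-2-(6-methylhepta-1,5-dien-2-yl)-2,3-dihydro-1-benzofuran-6(7H)-one (ortho-quinone methide) | C=C(CCC=C(C)C)[C@H]1CC2=C(O1)C(=C)C(=O)C(C(C)=O)=C2O | intermediate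
22 | 3-{[(2R)-5-acetyl-4,6-dihydroxy-2-(6-methylhepta-1,5-dien-2-yl)-2,3-dihydro-1-benzofuran-7-yl]methyl}-6-ethyl-4-hydroxy-5-methyl-2H-pyran-2-one | C=C(CCC=C(C)C)[C@H]1Cc2c(O)c(C(C)=O)c(O)c(Cc3c(O)c(C)c(CC)oc3=O)c2O1 | target

**Count and risks**

Total step count: 11. Longest linear sequence: 8 steps (step 1 or step 2, then steps 3, 4, 5, 6, 7, 8 and 11); steps 9 and 10 supply the pyranone.

Steps most likely to fail:

Step 5. The free diazo compound may add to the tethered alkene (dipolar cycloaddition or cyclopropanation) before the cobalt-bound radical abstracts hydrogen, or the ring may close with poor facial selectivity at this hindered, electron-rich carbene. The fallback replaces carbene insertion by a palladium heteroannulation; it sets out from 6 and comes back at 12.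
- Iodination of 6 with N-iodosuccinimide in CH2Cl2 should go ortho to the free hydroxyl and give 2-hydroxy-3-iodo-4,6-bis(methoxymethoxy)benzaldehyde F1.
- A Heck insertion followed by Tsuji–Trost-type closure with 7-methyl-3-methylideneocta-1,6-diene (myrcene) should give (2R)-4,6-bis(methoxymethoxy)-2-(6-methylhepta-1,5-dien-2-yl)-2,3-dihydro-1-benzofuran-7-carbaldehyde F2. Conditions: Pd2(dba)3 (zerovalent palladium), a chiral sulfinamide monophosphine ligand, K2CO3, toluene, 60–80 °C. The aryl group adds to the terminal carbon of the monosubstituted vinyl group, and the phenoxide closes onto the adjacent terminus of the allylpalladium unit under control of the ligand, which leaves exactly the 6-methylhepta-1,5-dien-2-yl group at C2.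
- Reductive amination of F2 with dimethylamine and NaBH(OAc)3 in 1,2-dichloroethane then gives 12.
- This path carries the C7 carbon from the start and so also by-passes step 6.

Step 6. Aminomethylation may be slow, or may not discriminate fully between C7 and C5. The fallback replaces direct aminomethylation by halogenation and cross-coupling; it sets out from 11 and comes back at 12.
- N-Bromosuccinimide (1.0 equiv) in CH2Cl2 at −78 °C should brominate the ring, not the alkenes, at the less hindered C7 and give (2R)-7-bromo-4,6-bis(methoxymethoxy)-2-(6-methylhepta-1,5-dien-2-yl)-2,3-dihydro-1-benzofuran F3. Regioisomers are easier to separate and assign at this simple stage.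
- Suzuki–Miyaura coupling of F3 with potassium [(dimethylamino)methyl]trifluoroborate should then give 12. Conditions: Pd(OAc)2, dicyclohexyl[2',4',6'-tri(propan-2-yl)biphenyl-2-yl]phosphane, Cs2CO3, THF–H2O, 80 °C.
- Should the discrimination between C7 and C5 prove inherently poor, the fallback given for step 5 removes the question.

Step 7. Deprotonation may stray to C2–H or C3–H2, with ring opening or erosion of configuration, or the hindered aryllithium may enolise the amide instead of adding to it. The fallback avoids strong base by bromination and Stille coupling; it sets out from 12 and comes back at 15.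
- 12 is first protonated with CF3CO2H (1 equiv) so that the amine is not oxidised. N-Bromosuccinimide in CH2Cl2 at 0 °C then brominates C5, the only open ring position, to give 1-[(2R)-5-bromo-4,6-bis(methoxymethoxy)-2-(6-methylhepta-1,5-dien-2-yl)-2,3-dihydro-1-benzofuran-7-yl]-N,N-dimethylmethanamine F4.
- Stille coupling with tributyl(1-ethoxyethenyl)stannane [Pd(PPh3)4 (zerovalent palladium), toluene, 100 °C] should give 1-[(2R)-5-(1-ethoxyethenyl)-4,6-bis(methoxymethoxy)-2-(6-methylhepta-1,5-dien-2-yl)-2,3-dihydro-1-benzofuran-7-yl]-N,N-dimethylmethanamine F5.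
- 2 M HCl in aqueous MeOH at rt then hydrolyses the enol ether to the acetyl group and removes both MOM groups in the same operation, giving 15.

Further compounds
F1 | step 5 | 2-hydroxy-3-iodo-4,6-bis(methoxymethoxy)benzaldehyde | O=Cc1c(O)c(I)c(OCOC)cc1OCOC
F2 | step 5 | (2R)-4,6-bis(methoxymethoxy)-2-(6-methylhepta-1,5-dien-2-yl)-2,3-dihydro-1-benzofuran-7-carbaldehyde | C=C(CCC=C(C)C)[C@H]1Cc2c(OCOC)cc(OCOC)c(C=O)c2O1
F3 | step 6 | (2R)-7-bromo-4,6-bis(methoxymethoxy)-2-(6-methylhepta-1,5-dien-2-yl)-2,3-dihydro-1-benzofuran | C=C(CCC=C(C)C)[C@H]1Cc2c(OCOC)cc(OCOC)c(Br)c2O1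
F4 | step 7 | 1-[(2R)-5-bromo-4,6-bis(methoxymethoxy)-2-(6-methylhepta-1,5-dien-2-yl)-2,3-dihydro-1-benzofuran-7-yl]-N,N-dimethylmethanamine | C=C(CCC=C(C)C)[C@H]1Cc2c(OCOC)c(Br)c(OCOC)c(CN(C)C)c2O1
F5 | step 7 | 1-[(2R)-5-(1-ethoxyethenyl)-4,6-bis(methoxymethoxy)-2-(6-methylhepta-1,5-dien-2-yl)-2,3-dihydro-1-benzofuran-7-yl]-N,N-dimethylmethanamine | C=C(CCC=C(C)C)[C@H]1Cc2c(OCOC)c(C(=C)OCC)c(OCOC)c(CN(C)C)c2O1
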